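Monday's flask leaves a leftover to read: at its last reading 34.4% of the substrate stands as mono adduct plus bis adduct, and those two hold 1.75 reagent per substrate converted.

| setting | Monday's | Sunday's | violet | amber | red |
|---|---|---|---|---|---|
| substrate | 0.50 mM | 0.50 mM | 0.50 mM | 0.50 mM | 0.50 mM |
| reagent | 0.35 mM | 1.6 mM | 1.25 mM | 0.400 mM | 0.250 mM |
| capture agent | 0.15 mM | 0.15 mM | 0.150 mM | 0.150 mM | 0.150 mM |
| remark | run made earlier | run made earlier |  |  |  |
| time |  |  | 2.5 min | 2.5 min | 2.5 min |

| run | time / s | mono adduct / % | bis adduct / % |
|---|---|---|---|
| Monday's | 20.0 | 12.1 | 14.0 |
| Monday's | 40.0 | 11.2 | 21.9 |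
| Monday's | 60.0 | 10.4 | 24.6 |
| Monday's | 80.0 | 8.5 | 25.9 |
| Sunday's | 20.0 | 4.9 | 72.7 |
| Sunday's | 40.0 | 1.6 | 89.0 |
| Sunday's | 60.0 | 0.7 | 93.4 |
| Sunday's | 80.0 | 0 | 95.8 |

(each reading ± 0.3 percentage points)

* which of these holds the largest part of the substrate at the end of violet (mono adduct / substrate / bis adduct)
* which of these holds the largest part of the substrate at the end of amber (mono adduct / substrate / bis adduct)
* which of these holds the largest part of the substrate at the end of red (mono adduct / substrate / bis adduct)
* mono adduct at the end of red, in percent of the substrate charged



Who holds the most at the end? Full conversion to bis adduct takes twice the substrate charge in reagent, and violet's reagent covers 1.25 of that need, so I expect bis adduct there, as in Sunday's flask. Reagent is the limiting reagent in amber and red, whose charges fall short of that need, and if the charge goes at 1.75 per substrate, my estimate leaves 54.4% and 71.5% of the substrate unconverted, so I expect substrate to hold the most in both.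

What becomes of red's mono adduct once the reagent thins out? Monday's mono adduct falls from 11.2% to 8.5% between 40.0 s and 80.0 s, which I read as a net half-life h of 1.68 min, the fall half-life, a reading that carries the scatter of those two points. Assuming that red stands at Monday's last reading at the same time, although red has less reagent, my own reckoning gives 5.25% at the end of red.

The forecast says bis adduct, substrate and substrate for violet, amber and red, and puts red's mono adduct at 7.5% (4.5% to 11.5%), higher than my figure, on the ground that “Monday's mono still fell slowly after the reagent ran out”.

Violet, amber and red give bis adduct, substrate and substrate, with 5.45% of mono adduct in red, inside the forecast's range.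

    mono adduct + capture agent → trapped intermediate (k = 70.0 L mol⁻¹ s⁻¹)
    reagent + mono adduct → bis adduct (k = 350 L mol⁻¹ s⁻¹)
    substrate + reagent → mono adduct (k = 71.0 L mol⁻¹ s⁻¹)

Red has not come to rest at 2.5 min: by 25.0 min its mono adduct is 0.00574%, its trapped intermediate has moved from 10.7% to 16.2% of the substrate charged, and its capture agent from 64.5% to 46.1% of its own charge, while its substrate stands at 66.9%. Carrying h that far from 5.45% gives <0.001%, less than the computed value.

For the same flask as red read at 10 min, h carried from red's end value gives 0.247% of mono adduct; the computed flask holds 0.462%.

The numbers in the tables are calculated with made-up constants; scatter was added.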